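**Plan**

- Retrosynthesis: the two interflavan C4–C8 bonds are cut first (epicatechin C4 to C8 of the middle catechin, then middle C4 to C8 of the terminal catechin). In the remaining catechin 3-O-ester of 1-hydroxy-6-oxocyclohex-2-ene-1-carboxylic acid (HCH), the C6 ketone goes back to a C5–C6 oxirane, the two oxirane C–O bonds to a ring alkene, and then the C1–OH bond and the ester C–O bond are cut.
- Enabling feature: in the HCH ring the quaternary carbinol C1 carries two arms, C2=C3 and C6(=O)–C5H2, that differ only in oxidation level. C1 is therefore latent in an achiral 1-hydroxycyclohexa-2,5-diene-1-carboxylate whose alkenes C2=C3 and C5=C6 are enantiotopic in the free acyl group and diastereotopic once on catechin.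
- Forward: Birch reduction of benzoic acid, esterification onto silylated (+)-catechin, C1 hydroxylation, desymmetrising hydroxyl-directed epoxidation (the oxirane closes), iodide opening with deiodination, and oxidation to the ketone. Two Lewis-acid C4→C8 couplings with C4-alkoxy flavans made from catechin and epicatechin follow, then one global desilylation.
- Stereochemistry: C2/C3 of the three flavan units come from (+)-catechin (twice) and (−)-epicatechin. C1 of the acyl group comes from the ligand-controlled choice between the two ring alkenes. Both C4 centres come from arene attack anti to the C3 oxygen (4α in the catechin unit, 4β in the epicatechin unit).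

Key step: step 5

Assumption: a single antipode of the bis-hydroxamic acid ligand is used in step 5; which antipode is matched to the (1S,5R,6R)-epoxide would be settled with both on a small scale.
Remark: the C4 ethers 12 and 16 are drawn 4β by analogy with the benzyl ether series; this centre is planarised on ionisation, so its configuration does not bear on the route.

Step 1
Reactants: 1 benzoic acid
Product: 2 cyclohexa-2,5-diene-1-carboxylic acid
Conditions: Na, NH3(l), EtOH, −78 °C; NH4Cl; aq HCl work-up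
Reagents that add atoms: none
Why: Birch reduction of a benzoate places the two new hydrogens at C1 and C4, so the skipped 2,5-diene acid should form without over-reduction.

Step 2
Reactants: 3 (+)-catechin
Product: 4 5,7,3',4'-tetra-O-TBS-(+)-catechin (3-OH free)
Conditions: TBSCl (4.4 equiv), imidazole, DMF, 0 °C → rt
Reagents that add atoms: tert-butyldimethylsilyl chloride, CC(C)(C)[Si](C)(C)Cl
Why: Silylation of the four acidic phenols is much faster than that of the hindered secondary C3 hydroxyl, so a slight excess of silyl chloride should leave the 3-OH free (chemoselective silyl ether formation).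

Step 3
Reactants: 4 5,7,3',4'-tetra-O-TBS-(+)-catechin; 2 cyclohexa-2,5-diene-1-carboxylic acid
Product: 5 tetra-O-TBS-catechin 3-O-(cyclohexa-2,5-diene-1-carboxylate)
Conditions: EDC·HCl, DMAP, CH2Cl2, 0 °C → rt
Reagents that add atoms: none
Why: Steglich esterification acylates the hindered C3 hydroxyl under mild conditions, and the acyl group is still achiral, so no stereocentre is at risk here.

Step 4
Reactants: 5 tetra-O-TBS-catechin 3-O-(cyclohexa-2,5-diene-1-carboxylate)
Product: 7 tetra-O-TBS-catechin 3-O-(1-hydroxycyclohexa-2,5-diene-1-carboxylate), via potassium dienolate 6 (not isolated)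
Conditions: KN(SiMe3)2, THF, −78 °C; then 2-(phenylsulfonyl)-3-phenyloxaziridine, −78 °C; aq NH4Cl at −78 °C
Reagents that add atoms: 2-(phenylsulfonyl)-3-phenyloxaziridine, O=S(=O)(c1ccccc1)N1OC1c1ccccc1
Why: The doubly allylic α-proton is removed cleanly and the cross-conjugated ester enolate, which reacts with electrophiles at C1 as in Birch reductive alkylation, should take up oxygen from the N-sulfonyloxaziridine at C1 (enolate α-hydroxylation); cold, buffered work-up guards the bis-allylic carbinol against dehydration to the benzoate.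

Step 5
Reactants: 7 tetra-O-TBS-catechin 3-O-(1-hydroxycyclohexa-2,5-diene-1-carboxylate)
Product: 8 tetra-O-TBS-catechin 3-O-[(1S,5R,6R)-5,6-epoxy-1-hydroxycyclohex-2-ene-1-carboxylate] (oxirane syn to the C1 hydroxyl)
Conditions: Hf(OtBu)4 (20 mol %), N,N'-dihydroxy-N,N'-bis(diphenylacetyl)-trans-cyclohexane-1,2-diamine (22 mol %, whichever enantiomer leads to epoxide 8), cumene hydroperoxide (1.2 equiv), 4 Å molecular sieves, toluene, 0 °C
Reagents that add atoms: cumene hydroperoxide, CC(C)(OO)c1ccccc1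
Why: Proposed new method: the tertiary hydroxyl of 7 and cumene hydroperoxide bind the tetravalent hafnium centre as alkoxide and peroxide, and the peroxide oxygen is passed in one concerted step to the alkene that the C2-symmetric ligand pocket holds within reach. The closest known reaction type is the hydroxyl-directed, ligand-controlled metal-peroxide epoxidation of tertiary allylic alcohols, including the desymmetrisation of bis-alkenyl carbinols; it has not been shown on a cyclohexa-2,5-dienyl carbinol that carries an ester on the carbinol carbon. The oxirane closes by [2+1] oxygen transfer onto C5=C6, both C–O bonds forming at once from the face that bears the hydroxyl, so C5 and C6 are set syn to the C1 oxygen by the metal tether. C1 becomes stereogenic only through the choice between the two diastereotopic ring alkenes, and this choice is made by the chiral ligand, the remote catechin stereocentres adding at most a small bias. The step needs group selectivity, syn-face selectivity and a stop at the mono-epoxide: the directing hydroxyl secures the face and the ligand the group, and since the mismatched mono-epoxide should be the one that is epoxidised a second time more quickly, a slight over-run is expected to raise the diastereomeric purity of 8 at the cost of some material. The ester on C1 disfavours ionisation of the bis-allylic carbinol, so the weakly Lewis-acidic alkoxide catalyst should be tolerated.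

Step 6
Reactants: 8 tetra-O-TBS-catechin 3-O-[(1S,5R,6R)-5,6-epoxy-1-hydroxycyclohex-2-ene-1-carboxylate]
Product: 10 tetra-O-TBS-catechin 3-O-[(1S,6R)-1,6-dihydroxycyclohex-2-ene-1-carboxylate] (cis-diol), via trans-iodohydrin 9 (not isolated)
Conditions: MgI2, toluene/Et2O, −60 → −20 °C; then Bu3SnH, Et3B, air, 0 °C → rt; aq NH4Cl
Reagents that add atoms: none
Why: Magnesium chelated between the C1 hydroxyl and the oxirane oxygen directs iodide anti to the distal, less hindered C5 (C6 is shielded by the quaternary, electron-poor C1), and radical deiodination with the tin hydride then leaves the C6 carbinol untouched (regioselective halohydrin opening of a 2,3-epoxy alcohol followed by radical dehalogenation).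

Step 7
Reactants: 10 tetra-O-TBS-catechin 3-O-[(1S,6R)-1,6-dihydroxycyclohex-2-ene-1-carboxylate]
Product: 11 tetra-O-TBS-catechin 3-O-[(1S)-1-hydroxy-6-oxocyclohex-2-ene-1-carboxylate]
Conditions: IBX, DMSO, rt
Reagents that add atoms: none
Why: IBX oxidises the secondary carbinol of a vicinal diol to the α-ketol without glycol cleavage, the tertiary C1 carbinol cannot be oxidised or epimerised, and the silyl ethers keep the phenols out of reach of the oxidant (hypervalent-iodine alcohol oxidation).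

Step 8
Reactants: 4 5,7,3',4'-tetra-O-TBS-(+)-catechin
Product: 12 (2R,3S,4S)-4-(2-ethoxyethoxy)-5,7,3',4'-tetra-O-TBS-flavan-3-ol (catechin unit, 4β-alkoxy)
Conditions: DDQ, 2-ethoxyethanol, CH2Cl2, rt
Reagents that add atoms: 2-ethoxyethanol, CCOCCO
Why: DDQ abstracts the benzylic C4 hydride of the electron-rich ring A and the alcohol traps the resulting cation, the established way to turn a protected flavan-3-ol into a C4 electrophile (benzylic oxidation with alcohol capture).

Step 9
Reactants: 11 tetra-O-TBS-catechin 3-O-[(1S)-1-hydroxy-6-oxocyclohex-2-ene-1-carboxylate]; 12 (2R,3S,4S)-4-(2-ethoxyethoxy)-5,7,3',4'-tetra-O-TBS-flavan-3-ol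
Product: 13 octa-O-TBS-catechin-(4α→8)-catechin, lower unit 3-O-[(1S)-1-hydroxy-6-oxocyclohex-2-ene-1-carboxylate]
Conditions: 11 (2.5 equiv, excess recovered), TMSOTf (0.5 equiv), CH2Cl2, −78 °C; aq NaHCO3
Reagents that add atoms: none
Why: TMSOTf ionises the C4 ether of 12 to a cation stabilised by the ring A oxygens, and C8 of 11, the only free position not flanked by two silyloxy groups, captures it anti to the C3 hydroxyl to give the 3,4-trans (4α) bond (Friedel–Crafts-type flavan coupling, the excess of nucleophile holding back self-condensation of 12).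

Step 10
Reactants: 14 (−)-epicatechin
Product: 15 5,7,3',4'-tetra-O-TBS-(−)-epicatechin (3-OH free)
Conditions: TBSCl (4.4 equiv), imidazole, DMF, 0 °C → rt
Reagents that add atoms: tert-butyldimethylsilyl chloride, CC(C)(C)[Si](C)(C)Cl
Why: As in step 2, the phenols are silylated far faster than the axial, hindered C3 hydroxyl (chemoselective silyl ether formation).

Step 11
Reactants: 15 5,7,3',4'-tetra-O-TBS-(−)-epicatechin
Product: 16 (2R,3R,4S)-4-(2-ethoxyethoxy)-5,7,3',4'-tetra-O-TBS-flavan-3-ol (epicatechin unit, 4β-alkoxy)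
Conditions: DDQ, 2-ethoxyethanol, CH2Cl2, rt
Reagents that add atoms: 2-ethoxyethanol, CCOCCO
Why: The same DDQ hydride abstraction and alcohol capture as in step 8 installs the C4 leaving group, the alcohol entering anti to the C2 aryl and C3 hydroxyl groups (benzylic oxidation with alcohol capture).

Step 12
Reactants: 13 octa-O-TBS-catechin-(4α→8)-catechin 3-O-HCH ester; 16 (2R,3R,4S)-4-(2-ethoxyethoxy)-5,7,3',4'-tetra-O-TBS-flavan-3-ol
Product: 17 dodeca-O-TBS-epicatechin-(4β→8)-catechin-(4α→8)-catechin, terminal unit 3-O-[(1S)-1-hydroxy-6-oxocyclohex-2-ene-1-carboxylate]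
Conditions: 13 (1.5 equiv, excess recovered), TMSOTf (0.5 equiv), CH2Cl2, −78 → −40 °C; aq NaHCO3
Reagents that add atoms: none
Why: The epicatechin C4 cation is captured by C8 of the upper catechin unit of 13 (both C6 positions lie between two silyloxy groups and the lower C8 is substituted), from the β face anti to the C2 aryl and C3 hydroxyl groups, giving the 4β (3,4-trans) bond (Friedel–Crafts-type flavan coupling of a dimeric nucleophile with a monomeric electrophile).

Step 13
Reactants: 17 dodeca-O-TBS-epicatechin-(4β→8)-catechin-(4α→8)-catechin 3-O-HCH ester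
Product: 18 epicatechin-(4β→8)-catechin-(4α→8)-catechin 3-O-[(1S)-1-hydroxy-6-oxocyclohex-2-ene-1-carboxylate] at the terminal unit (CNP0159807.2)
Conditions: HF·pyridine, pyridine, THF, 0 °C → rt; Sephadex LH-20
Reagents that add atoms: none
Why: Buffered fluoride cleaves all twelve aryl silyl ethers under mildly acidic, non-reductive conditions that should spare the base-sensitive α-hydroxy β-keto ester, its alkene and the acid-labile interflavan bonds (fluoride desilylation).

**Compound list**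

1 | benzoic acid | O=C(O)c1ccccc1 | starting material
2 | cyclohexa-2,5-diene-1-carboxylic acid | O=C(O)C1C=CCC=C1 | intermediate
3 | (+)-catechin, (2R,3S) | O[C@H]1Cc2c(O)cc(O)cc2O[C@@H]1c1ccc(O)c(O)c1 | starting material
4 | 5,7,3',4'-tetra-O-TBS-(+)-catechin | O[C@H]1Cc2c(O[Si](C)(C)C(C)(C)C)cc(O[Si](C)(C)C(C)(C)C)cc2O[C@@H]1c1ccc(O[Si](C)(C)C(C)(C)C)c(O[Si](C)(C)C(C)(C)C)c1 | intermediate
5 | tetra-O-TBS-catechin 3-O-(cyclohexa-2,5-diene-1-carboxylate) | O=C(C1C=CCC=C1)O[C@H]1Cc2c(O[Si](C)(C)C(C)(C)C)cc(O[Si](C)(C)C(C)(C)C)cc2O[C@@H]1c1ccc(O[Si](C)(C)C(C)(C)C)c(O[Si](C)(C)C(C)(C)C)c1 | intermediate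
6 | potassium dienolate of 5 (formed in the flask) | [K+].[O-]C(=C1C=CCC=C1)O[C@H]1Cc2c(O[Si](C)(C)C(C)(C)C)cc(O[Si](C)(C)C(C)(C)C)cc2O[C@@H]1c1ccc(O[Si](C)(C)C(C)(C)C)c(O[Si](C)(C)C(C)(C)C)c1 | intermediate
7 | tetra-O-TBS-catechin 3-O-(1-hydroxycyclohexa-2,5-diene-1-carboxylate) | OC1(C=CCC=C1)C(=O)O[C@H]1Cc2c(O[Si](C)(C)C(C)(C)C)cc(O[Si](C)(C)C(C)(C)C)cc2O[C@@H]1c1ccc(O[Si](C)(C)C(C)(C)C)c(O[Si](C)(C)C(C)(C)C)c1 | intermediate
8 | tetra-O-TBS-catechin 3-O-[(1S,5R,6R)-5,6-epoxy-1-hydroxycyclohex-2-ene-1-carboxylate], oxirane syn to OH | [C@H]12O[C@@H]2CC=C[C@@]1(O)C(=O)O[C@H]1Cc2c(O[Si](C)(C)C(C)(C)C)cc(O[Si](C)(C)C(C)(C)C)cc2O[C@@H]1c1ccc(O[Si](C)(C)C(C)(C)C)c(O[Si](C)(C)C(C)(C)C)c1 | intermediate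
9 | tetra-O-TBS-catechin 3-O-[(1S,5S,6S)-1,6-dihydroxy-5-iodocyclohex-2-ene-1-carboxylate], iodide trans to the C6 hydroxyl (formed in the flask) | O[C@@H]1[C@@H](I)CC=C[C@@]1(O)C(=O)O[C@H]1Cc2c(O[Si](C)(C)C(C)(C)C)cc(O[Si](C)(C)C(C)(C)C)cc2O[C@@H]1c1ccc(O[Si](C)(C)C(C)(C)C)c(O[Si](C)(C)C(C)(C)C)c1 | intermediate
10 | tetra-O-TBS-catechin 3-O-[(1S,6R)-1,6-dihydroxycyclohex-2-ene-1-carboxylate], cis-diol | O[C@@H]1CCC=C[C@@]1(O)C(=O)O[C@H]1Cc2c(O[Si](C)(C)C(C)(C)C)cc(O[Si](C)(C)C(C)(C)C)cc2O[C@@H]1c1ccc(O[Si](C)(C)C(C)(C)C)c(O[Si](C)(C)C(C)(C)C)c1 | intermediate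
11 | tetra-O-TBS-catechin 3-O-[(1S)-1-hydroxy-6-oxocyclohex-2-ene-1-carboxylate] | O=C1CCC=C[C@@]1(O)C(=O)O[C@H]1Cc2c(O[Si](C)(C)C(C)(C)C)cc(O[Si](C)(C)C(C)(C)C)cc2O[C@@H]1c1ccc(O[Si](C)(C)C(C)(C)C)c(O[Si](C)(C)C(C)(C)C)c1 | intermediate
12 | (2R,3S,4S)-4-(2-ethoxyethoxy)-5,7,3',4'-tetra-O-TBS-flavan-3-ol (from catechin) | O[C@H]1[C@@H](OCCOCC)c2c(O[Si](C)(C)C(C)(C)C)cc(O[Si](C)(C)C(C)(C)C)cc2O[C@@H]1c1ccc(O[Si](C)(C)C(C)(C)C)c(O[Si](C)(C)C(C)(C)C)c1 | intermediate
13 | octa-O-TBS-catechin-(4α→8)-catechin, lower unit 3-O-[(1S)-HCH ester] | O=C1CCC=C[C@@]1(O)C(=O)O[C@H]1Cc2c(O[Si](C)(C)C(C)(C)C)cc(O[Si](C)(C)C(C)(C)C)c([C@@H]3c4c(O[Si](C)(C)C(C)(C)C)cc(O[Si](C)(C)C(C)(C)C)cc4O[C@H](c4ccc(O[Si](C)(C)C(C)(C)C)c(O[Si](C)(C)C(C)(C)C)c4)[C@H]3O)c2O[C@@H]1c1ccc(O[Si](C)(C)C(C)(C)C)c(O[Si](C)(C)C(C)(C)C)c1 | intermediate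
14 | (−)-epicatechin, (2R,3R) | O[C@@H]1Cc2c(O)cc(O)cc2O[C@@H]1c1ccc(O)c(O)c1 | starting material
15 | 5,7,3',4'-tetra-O-TBS-(−)-epicatechin | O[C@@H]1Cc2c(O[Si](C)(C)C(C)(C)C)cc(O[Si](C)(C)C(C)(C)C)cc2O[C@@H]1c1ccc(O[Si](C)(C)C(C)(C)C)c(O[Si](C)(C)C(C)(C)C)c1 | intermediate
16 | (2R,3R,4S)-4-(2-ethoxyethoxy)-5,7,3',4'-tetra-O-TBS-flavan-3-ol (from epicatechin) | O[C@@H]1[C@@H](OCCOCC)c2c(O[Si](C)(C)C(C)(C)C)cc(O[Si](C)(C)C(C)(C)C)cc2O[C@@H]1c1ccc(O[Si](C)(C)C(C)(C)C)c(O[Si](C)(C)C(C)(C)C)c1 | intermediate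
17 | dodeca-O-TBS-epicatechin-(4β→8)-catechin-(4α→8)-catechin, terminal unit 3-O-[(1S)-HCH ester] | O=C1CCC=C[C@@]1(O)C(=O)O[C@H]1Cc2c(O[Si](C)(C)C(C)(C)C)cc(O[Si](C)(C)C(C)(C)C)c([C@@H]3c4c(O[Si](C)(C)C(C)(C)C)cc(O[Si](C)(C)C(C)(C)C)c([C@H]5c6c(O[Si](C)(C)C(C)(C)C)cc(O[Si](C)(C)C(C)(C)C)cc6O[C@H](c6ccc(O[Si](C)(C)C(C)(C)C)c(O[Si](C)(C)C(C)(C)C)c6)[C@@H]5O)c4O[C@H](c4ccc(O[Si](C)(C)C(C)(C)C)c(O[Si](C)(C)C(C)(C)C)c4)[C@H]3O)c2O[C@@H]1c1ccc(O[Si](C)(C)C(C)(C)C)c(O[Si](C)(C)C(C)(C)C)c1 | intermediate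
18 | epicatechin-(4β→8)-catechin-(4α→8)-catechin, terminal unit 3-O-[(1S)-1-hydroxy-6-oxocyclohex-2-ene-1-carboxylate] (CNP0159807.2) | O=C1CCC=C[C@@]1(O)C(=O)O[C@H]1Cc2c(O)cc(O)c([C@@H]3c4c(O)cc(O)c([C@H]5c6c(O)cc(O)cc6O[C@H](c6ccc(O)c(O)c6)[C@@H]5O)c4O[C@H](c4ccc(O)c(O)c4)[C@H]3O)c2O[C@@H]1c1ccc(O)c(O)c1 | target

**Step count and risks**

Total step count: 13. Longest linear sequence: 9 steps (steps 1, 3, 4, 5, 6, 7, 9, 12, 13).

Steps most likely to fail:

1. Step 5 (new method). The ligand may discriminate poorly between the two diastereotopic alkenes, the catalyst may turn over slowly on this hindered α-hydroxy ester, or the bis-allylic carbinol may dehydrate to the benzoate on the metal. The fallback uses known chemistry, sets out from 4 and comes back at 11. Birch reduction of salicylic acid (Na, NH3) should give 6-oxocyclohex-2-ene-1-carboxylic acid F1. Cold carbodiimide esterification of F1 with 4 (EDC·HCl, DMAP, 0 °C) should give tetra-O-TBS-catechin 3-O-(6-oxocyclohex-2-ene-1-carboxylate) F2, a β-keto ester expected to sit largely as its enol. α-Hydroxylation of F2 (dimethyldioxirane, or a cinchona-alkaloid phase-transfer catalyst with cumene hydroperoxide for stereocontrol) should give 11 together with its C1 epimer, tetra-O-TBS-catechin 3-O-[(1R)-1-hydroxy-6-oxocyclohex-2-ene-1-carboxylate] F3. These are diastereomers and are separated by chromatography.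

2. Step 12. The epicatechin cation may attack more than one ring A position of the dimer, or may be consumed by self-condensation of the electrophile, giving regioisomeric and higher oligomers. The fallback reverses the order of assembly with orthogonal activation, sets out from 16 and 12 and comes back at 17. Exchange of the C4 ether of 16 with phenylmethanethiol (BF3·OEt2, −78 °C) should give 4β-benzylthio-tetra-O-TBS-epicatechin F4. AgBF4 with 2,6-di-tert-butyl-4-methylpyridine activates only the thioether, so that C8 of 12, whose own C4 ether stays intact, captures the cation. This should give the dimeric electrophile octa-O-TBS-epicatechin-(4β→8)-[4β-(2-ethoxyethoxy)catechin] F5. TMSOTf then ionises F5 in the presence of 11, which has a single reactive position (C8), to give 17.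

3. Step 9. The silylated, 3-O-acylated nucleophile may attack sluggishly, so that self-condensation of the electrophile takes over. The fallback is a protecting-group-free condensation, sets out from 11 and comes back at 13. HF·pyridine desilylation of 11 should give catechin 3-O-[(1S)-1-hydroxy-6-oxocyclohex-2-ene-1-carboxylate] F6. Reduction of (+)-taxifolin with NaBH4 should give 2,3-trans-3,4-trans-leucocyanidin F7. F7 is condensed with an excess of F6 in dilute aqueous acid at rt, and the free dimer catechin-(4α→8)-catechin 3-O-HCH ester F8 is purified on Sephadex LH-20. Its eight phenols are then silylated (TBSCl, imidazole, DMF) as in step 2 to return to 13.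

**Further compounds**

F1 | step 5 | 6-oxocyclohex-2-ene-1-carboxylic acid | O=C1CCC=CC1C(=O)O
F2 | step 5 | tetra-O-TBS-catechin 3-O-(6-oxocyclohex-2-ene-1-carboxylate) | O=C1CCC=CC1C(=O)O[C@H]1Cc2c(O[Si](C)(C)C(C)(C)C)cc(O[Si](C)(C)C(C)(C)C)cc2O[C@@H]1c1ccc(O[Si](C)(C)C(C)(C)C)c(O[Si](C)(C)C(C)(C)C)c1
F3 | step 5 | tetra-O-TBS-catechin 3-O-[(1R)-1-hydroxy-6-oxocyclohex-2-ene-1-carboxylate] | O=C1CCC=C[C@]1(O)C(=O)O[C@H]1Cc2c(O[Si](C)(C)C(C)(C)C)cc(O[Si](C)(C)C(C)(C)C)cc2O[C@@H]1c1ccc(O[Si](C)(C)C(C)(C)C)c(O[Si](C)(C)C(C)(C)C)c1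
F4 | step 12 | 4β-benzylthio-5,7,3',4'-tetra-O-TBS-epicatechin | O[C@@H]1[C@@H](SCc3ccccc3)c2c(O[Si](C)(C)C(C)(C)C)cc(O[Si](C)(C)C(C)(C)C)cc2O[C@@H]1c1ccc(O[Si](C)(C)C(C)(C)C)c(O[Si](C)(C)C(C)(C)C)c1
F5 | step 12 | octa-O-TBS-epicatechin-(4β→8)-[4β-(2-ethoxyethoxy)catechin] | O[C@H]1[C@@H](OCCOCC)c2c(O[Si](C)(C)C(C)(C)C)cc(O[Si](C)(C)C(C)(C)C)c([C@H]3c4c(O[Si](C)(C)C(C)(C)C)cc(O[Si](C)(C)C(C)(C)C)cc4O[C@H](c4ccc(O[Si](C)(C)C(C)(C)C)c(O[Si](C)(C)C(C)(C)C)c4)[C@@H]3O)c2O[C@@H]1c1ccc(O[Si](C)(C)C(C)(C)C)c(O[Si](C)(C)C(C)(C)C)c1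
F6 | step 9 | catechin 3-O-[(1S)-1-hydroxy-6-oxocyclohex-2-ene-1-carboxylate] | O=C1CCC=C[C@@]1(O)C(=O)O[C@H]1Cc2c(O)cc(O)cc2O[C@@H]1c1ccc(O)c(O)c1
F7 | step 9 | (2R,3S,4R)-leucocyanidin (2,3-trans-3,4-trans-flavan-3,4-diol) | O[C@H]1[C@H](O)c2c(O)cc(O)cc2O[C@@H]1c1ccc(O)c(O)c1
F8 | step 9 | catechin-(4α→8)-catechin, lower unit 3-O-[(1S)-1-hydroxy-6-oxocyclohex-2-ene-1-carboxylate] | O=C1CCC=C[C@@]1(O)C(=O)O[C@H]1Cc2c(O)cc(O)c([C@@H]3c4c(O)cc(O)cc4O[C@H](c4ccc(O)c(O)c4)[C@H]3O)c2O[C@@H]1c1ccc(O)c(O)c1
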